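**Retrosynthetic overview**

- The target is a naphthalene with a 4-hydroxyphenyl group on C1, identical 2,4-dihydroxybenzoyl groups on C2 and C3, H on C4 and hydroxyls on C6 and C7. It is reached last from its heptamethyl ether 11 by cleavage of all seven methyl ethers.
- The strategy rests on this mapping: C2–C3 with its two aroyl carbonyls is the triple bond of a symmetric diaroylacetylene (8). C1 with its aryl group, C4 and ring A (C4a–C8a) are an ortho-methylbenzophenone (3).
- Key disconnection: C1–C2 and C3–C4 are formed by photoenolization of 3, [4+2] cycloaddition with 8 and loss of water. Ring B is the only ring formed; ring A and the three outer aryl rings are bought.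
- Ketone 3 comes from Friedel–Crafts acylation of 3,4-dimethoxytoluene. Ynedione 8 comes from double addition of BrMgC≡CMgBr to 2,4-dimethoxybenzaldehyde, then MnO2 oxidation.

Key step: step 4

Remark on the chemistry: the target is achiral. Diol 7 is carried as its meso/racemic mixture because both diastereomers give the same ynedione, and all phenols stay masked as methyl ethers until the last step.

**Route**

Step 1
Reactants: 1 3,4-dimethoxytoluene; 2 4-methoxybenzoyl chloride
Product: 3 (4,5-dimethoxy-2-methylphenyl)(4-methoxyphenyl)methanone
Conditions: AlCl3 (1.2 equiv), CH2Cl2, 0 °C to rt; cold 1 M HCl quench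
Reagents that add atoms: none
Why: Friedel–Crafts acylation should occur at the ring position para to the 3-methoxy group and ortho to the methyl group, the most activated free site, and stop after one acylation because the ketone deactivates the ring; no methoxy group sits ortho to the new carbonyl, so chelation-driven demethylation is not expected.

Step 2
Reactants: 4 ethynylmagnesium bromide (1.0 equiv); 5 2,4-dimethoxybenzaldehyde (2.0 equiv)
Product: 7 1,4-bis(2,4-dimethoxyphenyl)but-2-yne-1,4-diol (meso/racemic mixture), via bis(bromomagnesio)acetylene 6 (not isolated)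
Conditions: EtMgBr (1.0 equiv), THF, rt to 45 °C; then 5, THF, 0 °C to rt; H2O/sat. aq NH4Cl
Reagents that add atoms: none
Why: Ethylmagnesium bromide removes the remaining acetylenic proton to give the acetylene bis-Grignard reagent, which undergoes 1,2-addition to the aromatic aldehyde at both ends; the two carbinol centres form without control, which is immaterial because both are oxidised in step 3.

Step 3
Reactants: 7 1,4-bis(2,4-dimethoxyphenyl)but-2-yne-1,4-diol
Product: 8 1,4-bis(2,4-dimethoxyphenyl)but-2-yne-1,4-dione
Conditions: activated MnO2 (20 equiv), CH2Cl2, rt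
Reagents that add atoms: none
Why: Both carbinols are benzylic and propargylic, the alcohol class that MnO2 oxidises cleanly under neutral heterogeneous conditions, so both diastereomers should converge on the achiral ynedione without base or acid touching this Michael acceptor.

Step 4
Reactants: 3 (4,5-dimethoxy-2-methylphenyl)(4-methoxyphenyl)methanone (1.5 equiv); 8 1,4-bis(2,4-dimethoxyphenyl)but-2-yne-1,4-dione (1.0 equiv)
Product: 11 [6,7-dimethoxy-1-(4-methoxyphenyl)naphthalene-2,3-diyl]bis[(2,4-dimethoxyphenyl)methanone] (heptamethyl ether of the target), via (E)-hydroxy-ortho-quinodimethane 9 (not isolated), via 1-hydroxy-1,4-dihydronaphthalene cycloadduct 10 (not isolated)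
Conditions: hν (365 nm), degassed benzene (about 0.03 M), Ar, rt, 8 added slowly; then p-TsOH·H2O (0.2 equiv), 80 °C
Reagents that add atoms: none
Why: Excitation of the benzophenone chromophore of 3 and intersystem crossing give the triplet, whose carbonyl oxygen takes a hydrogen from the ortho methyl group through a six-membered transition state (1,5-hydrogen transfer); the short-lived (Z)-dienol returns to 3, whereas the (E)-dienol 9, with its hydroxyl turned away from the exocyclic methylene, should live long enough to be trapped. The electron-rich diene of 9 adds across the electron-poor triple bond of 8 in a thermal concerted [4+2] cycloaddition that forms C1–C2 and C3–C4 and closes the six-membered carbocyclic ring B onto ring A by intermolecular annulation, restoring the aromaticity of ring A. The closest known reaction type is the photoenolization/Diels–Alder trapping of 2-methylbenzophenones by acetylenedicarboxylates, followed by dehydration of the adducts to 1-arylnaphthalene-2,3-dicarbonyl compounds. The only new stereocentre, the carbinol carbon C1 of 10, forms as a racemate with nothing controlling it and disappears when acid ionises the doubly benzylic C1–OH and C4 loses a proton (formal 1,4-elimination of water), so the naphthalene forms without an oxidant. No regiochemical question arises because 8 is C2-symmetric and both orientations give the same adduct. The step needs chemoselective excitation and fast trapping: 365 nm light in oxygen-free benzene addresses the n,π* band of 3, the nonpolar solvent keeps the lowest triplet of the methoxylated benzophenone n,π*-like, and slow addition of the doubly activated ynedione limits its own light absorption while still intercepting 9 before it reketonises.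

Step 5
Reactants: 11 [6,7-dimethoxy-1-(4-methoxyphenyl)naphthalene-2,3-diyl]bis[(2,4-dimethoxyphenyl)methanone]
Product: 12 [6,7-dihydroxy-1-(4-hydroxyphenyl)naphthalene-2,3-diyl]bis[(2,4-dihydroxyphenyl)methanone] (CNP0304576.0)
Conditions: BBr3 (14 equiv), CH2Cl2, −78 °C to rt; then ice–H2O, 1 M HCl
Reagents that add atoms: none
Why: Lewis-acid-mediated aryl methyl ether cleavage (boron coordinates each ether oxygen and bromide attacks the methyl group by SN2) should remove all seven methyl groups, the two next to the carbonyls fastest through chelation, while the diaryl ketones and the naphthalene core are inert and the aryloxyboron species hydrolyse on acidic work-up.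

**Compound list**

1 | 3,4-dimethoxytoluene | Cc1ccc(OC)c(OC)c1 | starting material
2 | 4-methoxybenzoyl chloride | COc1ccc(cc1)C(Cl)=O | starting material
3 | (4,5-dimethoxy-2-methylphenyl)(4-methoxyphenyl)methanone | Cc1cc(OC)c(OC)cc1C(=O)c1ccc(OC)cc1 | intermediate
4 | ethynylmagnesium bromide | C#C[Mg]Br | starting material
5 | 2,4-dimethoxybenzaldehyde | COc1ccc(C=O)c(OC)c1 | starting material
6 | bis(bromomagnesio)acetylene | Br[Mg]C#C[Mg]Br | intermediate (not isolated)
7 | 1,4-bis(2,4-dimethoxyphenyl)but-2-yne-1,4-diol (mixture of meso and racemic diastereomers, descriptors left open) | COc1ccc(C(O)C#CC(O)c2ccc(OC)cc2OC)c(OC)c1 | intermediate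
8 | 1,4-bis(2,4-dimethoxyphenyl)but-2-yne-1,4-dione | COc1ccc(C(=O)C#CC(=O)c2ccc(OC)cc2OC)c(OC)c1 | intermediate
9 | (E)-(3,4-dimethoxy-6-methylidenecyclohexa-2,4-dien-1-ylidene)(4-methoxyphenyl)methanol, the (E)-photoenol of 3 | C=C1C=C(OC)C(OC)=C/C1=C(\O)c2ccc(OC)cc2 | intermediate (not isolated)
10 | [1-hydroxy-6,7-dimethoxy-1-(4-methoxyphenyl)-1,4-dihydronaphthalene-2,3-diyl]bis[(2,4-dimethoxyphenyl)methanone] (racemic) | OC1(c2ccc(OC)cc2)C(C(=O)c2ccc(OC)cc2OC)=C(C(=O)c2ccc(OC)cc2OC)Cc2cc(OC)c(OC)cc12 | intermediate (not isolated)
11 | [6,7-dimethoxy-1-(4-methoxyphenyl)naphthalene-2,3-diyl]bis[(2,4-dimethoxyphenyl)methanone] | COc1ccc(cc1)-c1c(C(=O)c2ccc(OC)cc2OC)c(C(=O)c2ccc(OC)cc2OC)cc2cc(OC)c(OC)cc12 | intermediate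
12 | [6,7-dihydroxy-1-(4-hydroxyphenyl)naphthalene-2,3-diyl]bis[(2,4-dihydroxyphenyl)methanone] | O=C(c1ccc(O)cc1O)c1cc2cc(O)c(O)cc2c(-c2ccc(O)cc2)c1C(=O)c1ccc(O)cc1O | target

**Step count**

Total: 5 steps. Longest linear sequence: 4 steps (steps 2, 3, 4, 5 from 4 and 5); the other branch is step 1, then steps 4 and 5.

**Steps most likely to fail**

Step 4 (key step). Several processes could spoil it:
- the ynedione may absorb the light itself and react photochemically, or quench the ketone triplet by energy transfer;
- charge-transfer character in the triplet of the trimethoxylated benzophenone may lower the efficiency of hydrogen transfer;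
- the photoenol may reketonise or be oxidised by traces of oxygen faster than it is trapped;
- the diaroylnaphthalene product may undergo secondary photolysis.

The fallback reaches the same ring B closure thermally and sets out from 3 (with 8 as dienophile), returning at 11.
- Wohl–Ziegler bromination of the methyl group of 3 (N-bromosuccinimide, AIBN, PhCF3, 80 °C) should give [2-(bromomethyl)-4,5-dimethoxyphenyl](4-methoxyphenyl)methanone F1.
- Hydrolysis (NaHCO3, H2O/dioxane, 60 °C) should give the hydroxymethyl ketone, which closes to the lactol 5,6-dimethoxy-1-(4-methoxyphenyl)-1,3-dihydroisobenzofuran-1-ol F2.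
- Warming F2 with 8 and catalytic AcOH in toluene (90 °C) should dehydrate it to 5,6-dimethoxy-1-(4-methoxyphenyl)isobenzofuran F3, which is trapped in the flask by Diels–Alder addition to 8. This should give the oxygen-bridged adduct [1,4-epoxy-6,7-dimethoxy-1-(4-methoxyphenyl)-1,4-dihydronaphthalene-2,3-diyl]bis[(2,4-dimethoxyphenyl)methanone] F4. Stronger acid is avoided because it would open the bridge to a 4-naphthol.
- Reductive removal of the bridging oxygen with iodotrimethylsilane made in the flask (Me3SiCl, NaI, MeCN, 0 °C) should give 11.

Step 5. Cleavage may stop at partly methylated stages, the boron chelates of the ortho-hydroxy ketones and the catechol may resist hydrolysis, and the free catechol may be oxidised by air during work-up. The fallback splits the deprotection into two mechanistically different stages and sets out from 11, returning at 12.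
- BCl3 (CH2Cl2, 0 °C) should remove only the two methyl groups ortho to the carbonyls by chelation, giving [6,7-dimethoxy-1-(4-methoxyphenyl)naphthalene-2,3-diyl]bis[(2-hydroxy-4-methoxyphenyl)methanone] F5.
- The remaining five ethers are then cleaved by nucleophilic attack of chloride in a pyridinium chloride melt (190 °C, Ar), with acidic work-up under argon, to give 12.

Step 2. The bis-Grignard reagent is sparingly soluble and may react at one end only, leaving mixtures of mono-adduct and diol, and the electron-rich propargylic carbinols may ionise during work-up. The fallback builds the diol stepwise through a lithium dianion and sets out from 4 and 5, returning at 7.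
- Addition of 4 (1.2 equiv) to 5 (THF, 0 °C) should give 1-(2,4-dimethoxyphenyl)prop-2-yn-1-ol F6, which is isolated.
- Double deprotonation with n-BuLi (2.1 equiv, THF, −78 °C) and addition of a second equivalent of 5 should give 7.

**Further compounds**

F1 | step 4 | [2-(bromomethyl)-4,5-dimethoxyphenyl](4-methoxyphenyl)methanone | COc1ccc(cc1)C(=O)c1cc(OC)c(OC)cc1CBr
F2 | step 4 | 5,6-dimethoxy-1-(4-methoxyphenyl)-1,3-dihydroisobenzofuran-1-ol (racemic) | OC1(c2ccc(OC)cc2)OCc2cc(OC)c(OC)cc12
F3 | step 4 | 5,6-dimethoxy-1-(4-methoxyphenyl)isobenzofuran | COc1ccc(cc1)C1=C2C=C(OC)C(OC)=CC2=CO1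
F4 | step 4 | [1,4-epoxy-6,7-dimethoxy-1-(4-methoxyphenyl)-1,4-dihydronaphthalene-2,3-diyl]bis[(2,4-dimethoxyphenyl)methanone] (racemic, relative configuration fixed by the bridge) | COc1ccc(cc1)C12OC(C(C(=O)c3ccc(OC)cc3OC)=C1C(=O)c1ccc(OC)cc1OC)c1cc(OC)c(OC)cc12
F5 | step 5 | [6,7-dimethoxy-1-(4-methoxyphenyl)naphthalene-2,3-diyl]bis[(2-hydroxy-4-methoxyphenyl)methanone] | COc1ccc(cc1)-c1c(C(=O)c2ccc(OC)cc2O)c(C(=O)c2ccc(OC)cc2O)cc2cc(OC)c(OC)cc12
F6 | step 2 | 1-(2,4-dimethoxyphenyl)prop-2-yn-1-ol (racemic) | COc1ccc(C(O)C#C)c(OC)c1
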